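C6–C7 in the middle of the 14-methylpentadecanoyl chain is cut first. Then come the ester bond C1–O at C1', the C3' carbinol (back to a ketone), C1'–C2' (aldol), and the bond from the inter-ring CH2 to C2 of the central oxazole.
Forward: both oxazole rings are bought ready-made and joined through their CH2 link by a Negishi coupling, so no ring is built. The sequence is ester to aldehyde, aldol with a dioxolanyl methyl ketone (brings C2'–C6'), acylation of C1'-OH with a pimelate half-ester, acid unmasking, ketone reduction, and last the anodic joining of the two chain halves.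
Stereochemistry: C4' and C5' come from a chiral-pool dioxolane ester, C1' from a diisopinocampheylboron aldol (reagent control plus 1,5-anti induction), and C3' from a C5'-OH-directed 1,3-anti reduction. C3' stays a ketone until C1'-OH is acylated, so the hydroxyl groups never have to be told apart.
Enabling feature: C6–C7 lies inside the unbranched, heteroatom-free (CH2)12 run C2–C13 of the acyl chain, four CH2 from the ester carbonyl C1 and six CH2 from the branch point C14. Each half is therefore a plain primary alkyl radical, that is, a carboxylic acid one carbon longer (pimelic half-ester and 9-methyldecanoic acid). The two CO2H groups are the only activating groups and leave as CO2 in the event itself.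
The two oxazole rings, the CH2 between them and the oxygenated carbons C1' and C3'–C5' sit seven or more bonds from the radical carbon, so the coupling can be run last, on the unprotected triol.

Key step: step 10

Remark on locants: the side chain runs from C1' (carbinol carbon on C4 of the central oxazole, bears the ester) to C6' (methyl). The acyl chain runs from C1 (C=O) to C15. The target is (1'R,3'S,4'R,5'S).
Assumption: all compounds marked as starting material in the list are taken to be catalogue compounds.

Step 1
Reactants: 1 5-(chloromethyl)-1,3-oxazole; 2 ethyl 2-chloro-1,3-oxazole-4-carboxylate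
Product: 4 ethyl 2-[(1,3-oxazol-5-yl)methyl]-1,3-oxazole-4-carboxylate, via oxazol-5-ylmethylzinc chloride 3 (not isolated)
Conditions: 1, Zn dust, LiCl, THF, 25 °C; then 2, Pd(OAc)2 (2 mol%), SPhos (4 mol%), THF, 25 to 50 °C
Reagents that add atoms: none
Why: LiCl-promoted zinc insertion into a heterobenzylic chloride followed by Negishi cross-coupling at the activated C2–Cl bond of 2 should work because the weakly basic organozinc leaves the ester, the oxazole C2–H and the newly formed inter-ring CH2 untouched.

Step 2
Reactants: 4 ethyl 2-[(1,3-oxazol-5-yl)methyl]-1,3-oxazole-4-carboxylate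
Product: 6 2-[(1,3-oxazol-5-yl)methyl]-1,3-oxazole-4-carbaldehyde, via aluminium hemiacetal 5 (not isolated)
Conditions: DIBAL-H, CH2Cl2, −78 °C; MeOH quench, aq. Rochelle salt
Reagents that add atoms: none
Why: In this DIBAL-H partial reduction of an ester the tetrahedral adduct 5 persists at −78 °C until the quench, so the aldehyde is released only when no hydride is left, as is routine for oxazole-4-carboxylates.

Step 3
Reactants: 7 methyl (4R,5S)-2,2,5-trimethyl-1,3-dioxolane-4-carboxylate
Product: 8 (4R,5S)-N-methoxy-N,2,2,5-tetramethyl-1,3-dioxolane-4-carboxamide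
Conditions: MeNH(OMe)·HCl, i-PrMgCl, THF, −20 to 0 °C
Reagents that add atoms: N,O-dimethylhydroxylamine hydrochloride, CNOC.Cl
Why: Weinreb amide formation from an ester with the magnesium amide made in the flask is fast at −20 °C, where the α-alkoxy centre is not enolised, and the trans-dioxolane is in any case the more stable epimer.

Step 4
Reactants: 8 (4R,5S)-N-methoxy-N,2,2,5-tetramethyl-1,3-dioxolane-4-carboxamide
Product: 10 1-[(4R,5S)-2,2,5-trimethyl-1,3-dioxolan-4-yl]ethan-1-one, via magnesium hemiaminal adduct 9 (not isolated)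
Conditions: MeMgBr, THF, −78 to 0 °C; aq. NH4Cl
Reagents that add atoms: methylmagnesium bromide, C[Mg]Br
Why: In the Weinreb ketone synthesis the chelated adduct 9 survives until the quench, which rules out a second addition and leaves both stereocentres untouched.

Step 5
Reactants: 10 1-[(4R,5S)-2,2,5-trimethyl-1,3-dioxolan-4-yl]ethan-1-one; 6 2-[(1,3-oxazol-5-yl)methyl]-1,3-oxazole-4-carbaldehyde
Product: 13 (3R)-3-hydroxy-3-{2-[(1,3-oxazol-5-yl)methyl]-1,3-oxazol-4-yl}-1-[(4R,5S)-2,2,5-trimethyl-1,3-dioxolan-4-yl]propan-1-one, via diisopinocampheylboron enolate 11 (not isolated), via boron aldolate 12 (not isolated)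
Conditions: 10, (−)-Ipc2BCl, Et3N, Et2O, 0 °C; 6 (in CH2Cl2), −78 to −20 °C; then MeOH, pH 7 buffer, 30% H2O2, 0 °C
Reagents that add atoms: none
Why: In this diisopinocampheylboron-mediated (Paterson) methyl ketone aldol, soft enolisation takes place on the methyl side only and the preformed, non-basic enolate 11 adds through a cyclic transition state to the Re face of 6; the (−)-Ipc ligands and the 1,5-anti preference exerted by the β-alkoxy oxygen on C5' are both expected to favour (1'R), and any (1'S) epimer is a separable diastereomer.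

Step 6
Reactants: 13 the (1'R)-aldol; 14 7-(tert-butoxy)-7-oxoheptanoic acid (mono-tert-butyl pimelate)
Product: 15 1-tert-butyl 7-[(1R)-1-{2-[(1,3-oxazol-5-yl)methyl]-1,3-oxazol-4-yl}-3-oxo-3-[(4R,5S)-2,2,5-trimethyl-1,3-dioxolan-4-yl]propyl] heptanedioate
Conditions: DCC, DMAP (10 mol%), CH2Cl2, −10 to 0 °C
Reagents that add atoms: none
Why: In this Steglich esterification C1'-OH is the only hydroxyl group of 13 because C3' is still a ketone, so the ester can go nowhere else, the C1'–O bond is not touched (retention), and low temperature with only catalytic DMAP should hold back E1cB loss of the new β-acyloxy group.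

Step 7
Reactants: 15 the tert-butyl ester, acetonide, ketone
Product: 16 7-{[(1R,4R,5S)-4,5-dihydroxy-1-{2-[(1,3-oxazol-5-yl)methyl]-1,3-oxazol-4-yl}-3-oxohexyl]oxy}-7-oxoheptanoic acid
Conditions: TFA–H2O 9:1, 0 °C to rt; toluene azeotrope
Reagents that add atoms: none
Why: Aqueous TFA acidolysis cleaves the tert-butyl ester and hydrolyses the isopropylidene acetal in one operation, while the secondary ester at C1' should survive because the protonated oxazole disfavours ionisation at C1' and acid does not trigger E1cB.

Step 8
Reactants: 16 the dihydroxy keto acid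
Product: 17 7-{[(1R,3S,4R,5S)-3,4,5-trihydroxy-1-{2-[(1,3-oxazol-5-yl)methyl]-1,3-oxazol-4-yl}hexyl]oxy}-7-oxoheptanoic acid
Conditions: Me4NBH(OAc)3, MeCN–AcOH 1:1, −30 to −20 °C; aq. Rochelle salt, MeOH co-evaporation
Reagents that add atoms: none
Why: In the Saksena–Evans hydroxyl-directed reduction boron bound to C5'-O delivers hydride intramolecularly through a chair transition state and sets C3' as (S), 1,3-anti to C5'-OH; this is the same face expected for direction by the α-hydroxyl on C4' (1,2-anti), and the reagent touches neither ester, acid nor oxazole.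

Step 9
Reactants: 18 7-bromoheptanoic acid; 19 isobutylmagnesium bromide
Product: 21 9-methyldecanoic acid, via bromomagnesium 7-bromoheptanoate 20 (not isolated)
Conditions: 19 (2.3 equiv), Li2CuCl4 (3 mol%), THF, −20 to 0 °C; 1 M HCl
Reagents that add atoms: none
Why: In this copper-catalysed (Kochi-type) sp3–sp3 coupling of a primary Grignard reagent with a primary bromide the first equivalent of 19 turns the acid into its inert carboxylate 20, a classical entry to iso-branched fatty acids.

Step 10
Reactants: 17 the triol pimelate half-ester; 21 9-methyldecanoic acid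
Product: 22 (1R,3S,4R,5S)-3,4,5-trihydroxy-1-{2-[(1,3-oxazol-5-yl)methyl]-1,3-oxazol-4-yl}hexyl 14-methylpentadecanoate
Conditions: 17 (1 equiv), 21 (8 equiv), KOH (5 mol% of total acid), MeOH, Pt anode/Pt cathode, undivided cell, ca. 200 mA cm−2, 10–15 °C, current cut while the bath is still weakly acidic
Reagents that add atoms: none
Why: At a smooth platinum anode under high current density the carboxylates of 17 and 21 are each oxidised by one electron and lose CO2, and the two primary radicals formed in the thin layer at the electrode, 5-(alkoxycarbonyl)pentyl and 8-methylnonyl, combine to make the C6–C7 bond while protons are reduced to H2 at the cathode. The closest known reaction type is the mixed (crossed) Kolbe electrolysis of an alkanedioic acid half-ester with a fatty acid, the classical way to lengthen and branch fatty acid chains. No ring is closed and no stereocentre is made, and C1', C3', C4' and C5' lie seven or more bonds from the radical carbon and are not touched. Cross-coupling over self-coupling of 17 is secured statistically by the eightfold excess of the cheap acid 21, and the hydrocarbon that this excess gives by self-coupling is non-polar and parts from the triol on a short column. The radical rather than the cationic (Hofer–Moest) course is secured by the structure, since both radical carbons are unbranched primary CH2 groups with no heteroatom or branch within four carbons, and by platinum, high current density and weakly acidic, only partly neutralised methanol. Oxidation of carboxylate in preference to the two oxazole rings, the inter-ring CH2 and the triol rests on the dense carboxylate layer that covers the anode under Kolbe conditions and keeps neutral groups away as it keeps the methanol away (isolated C=C bonds of unsaturated fatty acids, of similar ionisation energy, are known to survive), and stopping while the bath is acidic means no methoxide can cleave or shift the C1' ester.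

Compound list
1 | 5-(chloromethyl)-1,3-oxazole | ClCc1cnco1 | starting material
2 | ethyl 2-chloro-1,3-oxazole-4-carboxylate | CCOC(=O)c1coc(Cl)n1 | starting material
3 | oxazol-5-ylmethylzinc chloride (not isolated) | Cl[Zn]Cc1cnco1 | intermediate
4 | ethyl 2-[(1,3-oxazol-5-yl)methyl]-1,3-oxazole-4-carboxylate | CCOC(=O)c1coc(Cc2cnco2)n1 | intermediate
5 | diisobutylaluminium hemiacetal of 4 (not isolated) | CCOC(O[Al](CC(C)C)CC(C)C)c1coc(Cc2cnco2)n1 | intermediate
6 | 2-[(1,3-oxazol-5-yl)methyl]-1,3-oxazole-4-carbaldehyde | O=Cc1coc(Cc2cnco2)n1 | intermediate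
7 | methyl (4R,5S)-2,2,5-trimethyl-1,3-dioxolane-4-carboxylate | COC(=O)[C@@H]1OC(C)(C)O[C@H]1C | starting material
8 | (4R,5S)-N-methoxy-N,2,2,5-tetramethyl-1,3-dioxolane-4-carboxamide | CON(C)C(=O)[C@@H]1OC(C)(C)O[C@H]1C | intermediate
9 | bromomagnesium hemiaminal adduct of 8 and MeMgBr (not isolated) | CON(C)C(C)(O[Mg]Br)[C@@H]1OC(C)(C)O[C@H]1C | intermediate
10 | 1-[(4R,5S)-2,2,5-trimethyl-1,3-dioxolan-4-yl]ethan-1-one | CC(=O)[C@@H]1OC(C)(C)O[C@H]1C | intermediate
11 | diisopinocampheylboron enolate of 10, Ipc groups from (+)-α-pinene (not isolated) | C=C(OB([C@@H]1C[C@@H]2C[C@H]([C@H]1C)C2(C)C)[C@@H]1C[C@@H]2C[C@H]([C@H]1C)C2(C)C)[C@@H]1OC(C)(C)O[C@H]1C | intermediate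
12 | diisopinocampheylboron aldolate of 13 (not isolated) | B([C@@H]1C[C@@H]2C[C@H]([C@H]1C)C2(C)C)([C@@H]1C[C@@H]2C[C@H]([C@H]1C)C2(C)C)O[C@H](CC(=O)[C@@H]1OC(C)(C)O[C@H]1C)c1coc(Cc2cnco2)n1 | intermediate
13 | (3R)-3-hydroxy-3-{2-[(1,3-oxazol-5-yl)methyl]-1,3-oxazol-4-yl}-1-[(4R,5S)-2,2,5-trimethyl-1,3-dioxolan-4-yl]propan-1-one | O[C@H](CC(=O)[C@@H]1OC(C)(C)O[C@H]1C)c1coc(Cc2cnco2)n1 | intermediate
14 | 7-(tert-butoxy)-7-oxoheptanoic acid | CC(C)(C)OC(=O)CCCCCC(=O)O | starting material
15 | 1-tert-butyl 7-[(1R)-1-{2-[(1,3-oxazol-5-yl)methyl]-1,3-oxazol-4-yl}-3-oxo-3-[(4R,5S)-2,2,5-trimethyl-1,3-dioxolan-4-yl]propyl] heptanedioate | CC(C)(C)OC(=O)CCCCCC(=O)O[C@H](CC(=O)[C@@H]1OC(C)(C)O[C@H]1C)c1coc(Cc2cnco2)n1 | intermediate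
16 | 7-{[(1R,4R,5S)-4,5-dihydroxy-1-{2-[(1,3-oxazol-5-yl)methyl]-1,3-oxazol-4-yl}-3-oxohexyl]oxy}-7-oxoheptanoic acid | OC(=O)CCCCCC(=O)O[C@H](CC(=O)[C@H](O)[C@H](C)O)c1coc(Cc2cnco2)n1 | intermediate
17 | 7-{[(1R,3S,4R,5S)-3,4,5-trihydroxy-1-{2-[(1,3-oxazol-5-yl)methyl]-1,3-oxazol-4-yl}hexyl]oxy}-7-oxoheptanoic acid | OC(=O)CCCCCC(=O)O[C@H](C[C@H](O)[C@H](O)[C@H](C)O)c1coc(Cc2cnco2)n1 | intermediate
18 | 7-bromoheptanoic acid | OC(=O)CCCCCCBr | starting material
19 | isobutylmagnesium bromide | CC(C)C[Mg]Br | starting material
20 | bromomagnesium 7-bromoheptanoate (not isolated) | Br[Mg]OC(=O)CCCCCCBr | intermediate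
21 | 9-methyldecanoic acid | CC(C)CCCCCCCC(=O)O | intermediate
22 | (1R,3S,4R,5S)-3,4,5-trihydroxy-1-{2-[(1,3-oxazol-5-yl)methyl]-1,3-oxazol-4-yl}hexyl 14-methylpentadecanoate | CC(C)CCCCCCCCCCCCC(=O)O[C@H](C[C@H](O)[C@H](O)[C@H](C)O)c1coc(Cc2cnco2)n1 | target

Total step count: 10. Longest linear sequence: 7 steps (1, 2, 5, 6, 7, 8, 10; the branch 3, 4, 5, 6, 7, 8, 10 is equally long).

Steps most likely to fail

Step 10. Anodic oxidation of the oxazole rings or of the methylene between them may compete with carboxylate oxidation. The polar substrate may passivate the electrode, and the valuable radical may be lost to disproportionation or self-coupling. The fallback sets out from 13 and comes back at 22, and finishes the chain before it meets the heterocycle. 12-Bromododecanoic acid and 19 are coupled under the conditions of step 9 to 14-methylpentadecanoic acid F1. Steglich esterification of 13 with this acid gives the keto acetonide ester F2. Aqueous TFA then frees the dihydroxy ketone ester F3, and the Saksena–Evans reduction of step 8 gives 22.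

Step 6. Base-induced E1cB elimination across C1'–C2' may overtake acylation, and the β-acyloxy ketone may also be lost in the same way in step 7. The fallback sets out from 13 and comes back at 17, and never passes through a β-acyloxy ketone. Narasaka–Prasad reduction of 13 (Et2BOMe, NaBH4, THF–MeOH, −78 °C) gives the 1',3'-syn diol F4. Mono-acylation follows at the less hindered C1'-OH, which stands next to the flat oxazole ring, whereas C3'-OH is flanked by the substituted dioxolane. With a fivefold excess of pimelic acid (DCC, cat. DMAP, 0 °C) this gives the acetonide half-ester F5. Aqueous acetic acid (80%, 40 °C) then removes the acetonide to give 17.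

Step 8. Facial selectivity may be poor if C4'-OH and C5'-OH compete for boron, and the acyl group may shift from C1'-O to the new C3'-OH. The fallback sets out from 15 and comes back at 17, and moves the reduction to the protected stage with a different control element. Zn(BH4)2 (Et2O–CH2Cl2, −40 °C) reduces 15 under Cram-chelate control, with zinc held between the ketone oxygen and the dioxolane oxygen on C4'. This gives the 3',4'-anti alcohol F6, and the aqueous TFA treatment of step 7 then gives 17.

Further compounds
F1 | step 10 | 14-methylpentadecanoic acid | CC(C)CCCCCCCCCCCCC(=O)O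
F2 | step 10 | (1R)-1-{2-[(1,3-oxazol-5-yl)methyl]-1,3-oxazol-4-yl}-3-oxo-3-[(4R,5S)-2,2,5-trimethyl-1,3-dioxolan-4-yl]propyl 14-methylpentadecanoate | CC(C)CCCCCCCCCCCCC(=O)O[C@H](CC(=O)[C@@H]1OC(C)(C)O[C@H]1C)c1coc(Cc2cnco2)n1
F3 | step 10 | (1R,4R,5S)-4,5-dihydroxy-1-{2-[(1,3-oxazol-5-yl)methyl]-1,3-oxazol-4-yl}-3-oxohexyl 14-methylpentadecanoate | CC(C)CCCCCCCCCCCCC(=O)O[C@H](CC(=O)[C@H](O)[C@H](C)O)c1coc(Cc2cnco2)n1
F4 | step 6 | (1R,3S)-1-{2-[(1,3-oxazol-5-yl)methyl]-1,3-oxazol-4-yl}-3-[(4S,5S)-2,2,5-trimethyl-1,3-dioxolan-4-yl]propane-1,3-diol | O[C@H](C[C@H](O)[C@@H]1OC(C)(C)O[C@H]1C)c1coc(Cc2cnco2)n1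
F5 | step 6 | 7-{[(1R,3S)-3-hydroxy-1-{2-[(1,3-oxazol-5-yl)methyl]-1,3-oxazol-4-yl}-3-[(4S,5S)-2,2,5-trimethyl-1,3-dioxolan-4-yl]propyl]oxy}-7-oxoheptanoic acid | OC(=O)CCCCCC(=O)O[C@H](C[C@H](O)[C@@H]1OC(C)(C)O[C@H]1C)c1coc(Cc2cnco2)n1
F6 | step 8 | 1-tert-butyl 7-[(1R,3S)-3-hydroxy-1-{2-[(1,3-oxazol-5-yl)methyl]-1,3-oxazol-4-yl}-3-[(4S,5S)-2,2,5-trimethyl-1,3-dioxolan-4-yl]propyl] heptanedioate | CC(C)(C)OC(=O)CCCCCC(=O)O[C@H](C[C@H](O)[C@@H]1OC(C)(C)O[C@H]1C)c1coc(Cc2cnco2)n1
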